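(The data are calculated with constants of no real substance; noise was put on by code.)

Time is the same for alpha and zeta, 15 h, while temperature, loading and the way substrate goes in differ, so we ask what each change buys in rate.

| flask | substrate | reagent | catalyst | temperature | remark | time |
|---|---|---|---|---|---|---|
| violet | 0.20 M (fed, over 15 min) | 0.90 equiv | 1.7 mol% | 45 °C | run made earlier |  |
| blue | 0.20 M (fed, over 15 min) | 0.90 equiv | 3.9 mol% | 70 °C | run made earlier |  |
| alpha | 0.20 M (fed, over 15 min) | 0.900 equiv | 2.5 mol% | 50 °C |  | 15 h |
| zeta | 0.20 M | 0.900 equiv | 1.2 mol% | 90 °C | everything together at the start | 15 h |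

- violet (time / h: target / %): 0.667: 5; 2.00: 28; 4.00: 46; 5.00: 53; 8.00: 65
- blue (time / h: target / %): 0.250: 11; 0.667: 41; 1.33: 59; 2.00: 67; 3.00: 74

(each reading ± 1.5 percentage points)

* which of the two ends with the higher amount of target, in percent of the substrate charged ("neither" if they lie within 2 percentage points) (alpha / zeta / neither)
* target at the end, in percent of the substrate charged, alpha
* target at the end, in percent of the substrate charged, zeta

We freeze one number per flask, the rate number w: the rate of forming target, as a fraction of the charge per hour, divided by the fraction of substrate left and by the reagent left on the same scale. Reagent is the limiting reagent, so the cap is 90.0%. Integrating this rule gives a logarithm that climbs in time in proportion to w and to the excess of substrate over reagent. The readings then give w = 0.312 h⁻¹ for violet and 1.29 h⁻¹ for blue. Per mol% of catalyst, blue reads 1.80 times violet. We take that as a constant factor per degree and scale by loading, which gives alpha 0.515 h⁻¹ and zeta 0.632 h⁻¹, the rate number of zeta.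

The feed of 15 min is short beside 15 h, so we let alpha start at once, at 0.464 h⁻¹, and zeta at 0.569 h⁻¹. Integrated, our rule ends alpha at 82.9%, where the substrate term of the rule has fallen to 17.1% of its start and the reagent term to a smaller 7.90%. The same rule ends zeta at 84.6%. Zeta's rate number is 1.23 times alpha's, yet in our rule zeta gains 1.7 percentage points over alpha, less than the margin.

The forecast says neither, with 82% and 81%. Our zeta stands higher, as the forecast shaded zeta down: “Deactivation or side reactions could lower it”.

The flask gives 82.9% for alpha and 83.0% for zeta, so the answer is neither.

    substrate + catalyst ⇌ catalyst + intermediate (K = 2.80, k = 1150 M⁻¹ h⁻¹, Ea = 69.0 kJ mol⁻¹, ΔH = −62.0 kJ mol⁻¹)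
    reagent + catalyst + intermediate → catalyst + target (k = 713 M⁻² h⁻¹, Ea = 52.0 kJ mol⁻¹)
    (constants at 50 °C)

At the end zeta holds 14.0% substrate and 3.07% intermediate, alpha 4.53% and 12.6%. Take 0.632 h⁻¹ to zeta's recipe at 0.050 M of substrate, letting w follow [substrate] and [catalyst], which fall together at fixed loading: w becomes 0.0395 h⁻¹, and the rule gives 34.1%. The flask at that charge ends at 30.0%, below the forecast's 81% for zeta.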